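**Plan**

- Numbering (eremophilane): ring A = C1=C2, C3 (O-acyl), C4 (CH3), C5 (quaternary, CH3), C10; ring B = C5, C6, C7 (=CMe2), C8 (C=O), C9=C10.
- Enabling feature: C10 is an sp2 carbon (part of C9=C10) bonded to the quaternary C5 shared by both rings. The C5–C10 bond can therefore be made by adding a C10 enol triflate across a trisubstituted C5=C6 alkene, which keeps C9=C10 and leaves a vinyl group on C5 for ring B.
- Retrosynthetic cuts, in order: C3–O acyl bond; C7=C11 (acetone aldol); C1=C2 (dehydrogenation); C6=C7 (ring-closing metathesis); C5–C10 (Heck); C9–C10 (ester enolate acylation); C3–C4 (allylboration).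
- Forward order: open chain C8–C9–C10–C1–C2–C3–C4–C5=C6, then ring A (Heck), ring B (metathesis), C1=C2, isopropylidene, side-chain ester.
- Stereochemistry: C3 and C4 by chirality transfer from an (R)-α-methyl allylboronate made by sparteine-mediated lithiation–borylation; C5 from C4 through allylic 1,3-strain in the Heck closure; C6' of the acid from (S)-2-methylbutan-1-ol.

Key step: step 8

Assumption: the (Z)-but-2-en-2-yl pinacol boronate used in step 2 is taken as a catalogue compound (otherwise it is the syn-hydroboration product of but-2-yne with pinacolborane).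
Assumption: the enantiomer of BINAP is chosen so that its face preference matches the substrate bias in step 8; which enantiomer matches is not known in advance.
Abbreviation: TBS = tert-butyldimethylsilyl.

**Step 1**
Reactants: 1 ethanol; 2 N,N-diisopropylcarbamoyl chloride
Product: 3 ethyl N,N-diisopropylcarbamate
Conditions: Et3N, CH2Cl2, reflux
Reagents that add atoms: none
Why: O-Carbamoylation (nucleophilic acyl substitution at the carbamoyl chloride) installs the carbamate that later directs and stabilises the α-lithiation; no stereocentre is formed.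

**Step 2**
Reactants: 3 ethyl N,N-diisopropylcarbamate; 4 (Z)-2-(but-2-en-2-yl)-4,4,5,5-tetramethyl-1,3,2-dioxaborolane
Product: 7 2-[(2R,3E)-3-methylpent-3-en-2-yl]-4,4,5,5-tetramethyl-1,3,2-dioxaborolane, via lithiated carbamate 5 (not isolated), via boron ate complex 6 (not isolated)
Conditions: s-BuLi, (−)-sparteine, Et2O, −78 °C; 4, −78 °C; MgBr2·OEt2, −78 °C → reflux; aq. NH4Cl
Reagents that add atoms: none
Why: Sparteine-mediated enantioselective α-lithiation of the O-alkyl carbamate gives a configurationally stable (S)-organolithium, which is borylated with retention and then undergoes a stereospecific 1,2-metallate rearrangement (lithiation–borylation) in which the butenyl group migrates with inversion as the carbamate leaves, so the boron-bearing carbon should be R and the alkene geometry of 4 is carried over.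

**Step 3**
Reactants: 7 2-[(2R,3E)-3-methylpent-3-en-2-yl]-4,4,5,5-tetramethyl-1,3,2-dioxaborolane; 8 methyl 4-oxobutanoate
Product: 11 (5S)-5-[(2R,3Z)-3-methylpent-3-en-2-yl]oxolan-2-one, via borate ester 9 (not isolated), via hydroxy ester 10 (not isolated)
Conditions: toluene, 23–40 °C; aq. NaHCO3; then p-TsOH·H2O (cat.), CH2Cl2, 23 °C
Reagents that add atoms: none
Why: Carbonyl allylboration through a closed chair-like transition state in which the (E)-γ-methyl is equatorial (anti C3/C4) and the α-methyl axial, away from the β-methyl (allylic 1,2-strain) and the pinacol ring, so the (R)-boronate should transfer its chirality to (3S,4R) and give the (Z)-trisubstituted alkene, after which acid closes the γ-lactone.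

**Step 4**
Reactants: 11 (5S)-5-[(2R,3Z)-3-methylpent-3-en-2-yl]oxolan-2-one
Product: 12 (4S,5R,6Z)-4-hydroxy-N-methoxy-N,5,6-trimethyloct-6-enamide
Conditions: MeNHOMe·HCl, i-PrMgCl, THF, −20 → 0 °C; aq. NH4Cl
Reagents that add atoms: N,O-dimethylhydroxylamine hydrochloride, CNOC.Cl
Why: Aminolysis of the lactone by the chloromagnesium amide of N,O-dimethylhydroxylamine opens the ring to the N-methoxy-N-methylamide without touching either stereocentre.

**Step 5**
Reactants: 12 (4S,5R,6Z)-4-hydroxy-N-methoxy-N,5,6-trimethyloct-6-enamide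
Product: 13 (4S,5R,6Z)-4-(TBS-oxy)-N-methoxy-N,5,6-trimethyloct-6-enamide
Conditions: TBSOTf, 2,6-lutidine, CH2Cl2, −78 → 0 °C
Reagents that add atoms: tert-butyldimethylsilyl trifluoromethanesulfonate, CC(C)(C)[Si](C)(C)OS(=O)(=O)C(F)(F)F
Why: Silylation of the hindered secondary alcohol with the silyl triflate and a non-nucleophilic base, carried out at once so that the hydroxy amide cannot revert to the lactone.

**Step 6**
Reactants: 13 (4S,5R,6Z)-4-(TBS-oxy)-N-methoxy-N,5,6-trimethyloct-6-enamide; 14 methyl acetate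
Product: 16 methyl (6S,7R,8Z)-6-(TBS-oxy)-7,8-dimethyl-3-oxodec-8-enoate, via lithium enolate 15 (not isolated)
Conditions: LiN(i-Pr)2, MeOAc, THF, −78 °C; then 13, −78 → −40 °C; aq. NH4Cl
Reagents that add atoms: none
Why: Crossed Claisen-type acylation of the lithium ester enolate by the N-methoxy-N-methylamide, whose chelated tetrahedral adduct collapses to the β-keto ester only on work-up, forms the C9–C10 bond.

**Step 7**
Reactants: 16 methyl (6S,7R,8Z)-6-(TBS-oxy)-7,8-dimethyl-3-oxodec-8-enoate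
Product: 17 methyl (2Z,6S,7R,8Z)-6-(TBS-oxy)-7,8-dimethyl-3-{[(trifluoromethyl)sulfonyl]oxy}deca-2,8-dienoate
Conditions: Tf2O, aq. LiOH, toluene, 5 °C
Reagents that add atoms: trifluoromethanesulfonic anhydride, O=S(=O)(C(F)(F)F)OS(=O)(=O)C(F)(F)F
Why: O-Triflation of the lithium-chelated enolate of the β-keto ester (enol triflate formation), the chelate holding the ester and the enolate oxygen on the same side so that the (Z)-enol triflate needed for ring B should result.

**Step 8**
Reactants: 17 methyl (2Z,6S,7R,8Z)-6-(TBS-oxy)-7,8-dimethyl-3-{[(trifluoromethyl)sulfonyl]oxy}deca-2,8-dienoate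
Product: 18 methyl (2Z)-2-[(2R,3R,4S)-4-(TBS-oxy)-2-ethenyl-2,3-dimethylcyclohexylidene]acetate
Conditions: Pd(OAc)2 (10 mol %), BINAP (20 mol %, matched enantiomer), K2CO3, toluene, 60 °C
Reagents that add atoms: none
Why: Zerovalent palladium, formed in the flask from Pd(OAc)2 and BINAP, inserts into the C10–O bond of the enol triflate with retention, the cationic alkenylpalladium adds syn across C5=C6, and β-hydride elimination from the methyl group on C6 (the only β-hydrogens, since C5 has become quaternary) leaves a vinyl group on C5; this is an intramolecular Heck reaction of an alkenyl triflate with a trisubstituted alkene, a known route to all-carbon quaternary centres. Ring A closes through the C5–C10 bond in the 6-exo-trig mode. The new stereocentre C5 is controlled by C4: allylic 1,3-strain with the methyl on C6, which is cis to C4 on the (Z)-alkene, holds H-4 in the alkene plane, so C10, tethered through C3–C2–C1, should add to the face away from the C4 methyl and the two methyl groups end up cis, a preference the chiral diphosphine is meant to reinforce. The step needs face selectivity at C5 and retention of the (Z)-geometry at C9=C10; the first rests on the (Z)-alkene/C4 pair, the second on the stereospecific oxidative addition and syn insertion. The weak carbonate base is chosen so that the triflate is not eliminated to an allenoate or alkynoate.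

**Step 9**
Reactants: 18 methyl (2Z)-2-[(2R,3R,4S)-4-(TBS-oxy)-2-ethenyl-2,3-dimethylcyclohexylidene]acetate
Product: 19 (2Z)-2-[(2R,3R,4S)-4-(TBS-oxy)-2-ethenyl-2,3-dimethylcyclohexylidene]-N-methoxy-N-methylacetamide
Conditions: MeNHOMe·HCl, i-PrMgCl, THF, −20 → 0 °C; aq. NH4Cl
Reagents that add atoms: N,O-dimethylhydroxylamine hydrochloride, CNOC.Cl
Why: Ester aminolysis by the chloromagnesium amide gives the N-methoxy-N-methylamide; the β,β-disubstituted enoate is not prone to conjugate addition, and the cold, weakly basic medium should leave the (Z)-geometry intact.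

**Step 10**
Reactants: 19 (2Z)-2-[(2R,3R,4S)-4-(TBS-oxy)-2-ethenyl-2,3-dimethylcyclohexylidene]-N-methoxy-N-methylacetamide
Product: 20 (1Z)-1-[(2R,3R,4S)-4-(TBS-oxy)-2-ethenyl-2,3-dimethylcyclohexylidene]but-3-en-2-one
Conditions: CH2=CHMgBr, THF, −78 → 0 °C; inverse quench into cold 1 M HCl
Reagents that add atoms: vinylmagnesium bromide, C=C[Mg]Br
Why: Grignard addition to the N-methoxy-N-methylamide stops at the magnesium-chelated tetrahedral adduct, and the cold acidic quench releases the divinyl ketone while keeping the liberated amine protonated.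

**Step 11**
Reactants: 20 (1Z)-1-[(2R,3R,4S)-4-(TBS-oxy)-2-ethenyl-2,3-dimethylcyclohexylidene]but-3-en-2-one
Product: 21 (4aR,5R,6S)-6-(TBS-oxy)-4a,5-dimethyl-5,6,7,8-tetrahydronaphthalen-2(4aH)-one
Conditions: second-generation Hoveyda–Grubbs catalyst RuCl2(=CH–C6H4-2-O-i-Pr)(H2IMes) (5 mol %), toluene, 80 °C
Reagents that add atoms: none
Why: Ring-closing olefin metathesis between the C5 vinyl group and the enone vinyl group forms C6=C7 and closes ring B with loss of ethene, the (Z)-geometry at C9=C10 holding the two alkenes within reach.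

**Step 12**
Reactants: 21 (4aR,5R,6S)-6-(TBS-oxy)-4a,5-dimethyl-5,6,7,8-tetrahydronaphthalen-2(4aH)-one
Product: 22 (4aR,5R,6S)-6-(TBS-oxy)-4a,5-dimethyl-4,4a,5,6,7,8-hexahydronaphthalen-2(3H)-one
Conditions: H2 (1 atm), RhCl(PPh3)3 (5 mol %), toluene, 23 °C
Reagents that add atoms: none
Why: Homogeneous hydrogenation with RhCl(PPh3)3 reduces the disubstituted C6=C7 bond of the cross-conjugated dienone and spares the trisubstituted C9=C10 bond, the selectivity known for 1,4-dien-3-ones of the steroid series.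

**Step 13**
Reactants: 22 (4aR,5R,6S)-6-(TBS-oxy)-4a,5-dimethyl-4,4a,5,6,7,8-hexahydronaphthalen-2(3H)-one
Product: 23 (4aR,5R,6S)-6-(TBS-oxy)-4a,5-dimethyl-4,4a,5,6-tetrahydronaphthalen-2(3H)-one
Conditions: chloranil, t-BuOH, reflux
Reagents that add atoms: none
Why: Quinone dehydrogenation through the C8(9),C10(1)-dienol, from which chloranil abstracts hydride at C2, should give the linear 1,9-dien-8-one as in the conversion of 4-en-3-ones into 4,6-dien-3-ones; C1 is the only γ-position at this stage, which is why the isopropylidene group is added afterwards.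

**Step 14**
Reactants: 23 (4aR,5R,6S)-6-(TBS-oxy)-4a,5-dimethyl-4,4a,5,6-tetrahydronaphthalen-2(3H)-one; 24 acetone
Product: 27 (4aR,5R,6S)-6-(TBS-oxy)-3-(2-hydroxypropan-2-yl)-4a,5-dimethyl-4,4a,5,6-tetrahydronaphthalen-2(3H)-one (both epimers at the new centre), via lithium enolate 25 (not isolated), via zinc enolate 26 (not isolated)
Conditions: LiN(i-Pr)2, THF, −78 °C; ZnCl2; acetone, −78 → −40 °C; aq. NH4Cl
Reagents that add atoms: none
Why: Kinetic deprotonation at C7, the only α'-position, gives the cross-conjugated enolate, and its zinc enolate undergoes a directed aldol addition to acetone with little retro-aldol; the C7 centre formed here is removed in the next step.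

**Step 15**
Reactants: 27 (4aR,5R,6S)-6-(TBS-oxy)-3-(2-hydroxypropan-2-yl)-4a,5-dimethyl-4,4a,5,6-tetrahydronaphthalen-2(3H)-one
Product: 29 (4aR,5R,6S)-6-(TBS-oxy)-4a,5-dimethyl-3-(propan-2-ylidene)-4,4a,5,6-tetrahydronaphthalen-2(3H)-one, via tertiary mesylate 28 (not isolated)
Conditions: MsCl, Et3N, CH2Cl2, 0 °C; then DBU, 23 °C
Reagents that add atoms: none
Why: Mesylation of the tertiary alcohol followed by E1cB elimination through the C7 enolate places the new double bond in conjugation with C8=O as the isopropylidene group.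

**Step 16**
Reactants: 29 (4aR,5R,6S)-6-(TBS-oxy)-4a,5-dimethyl-3-(propan-2-ylidene)-4,4a,5,6-tetrahydronaphthalen-2(3H)-one
Product: 30 (4aR,5R,6S)-6-hydroxy-4a,5-dimethyl-3-(propan-2-ylidene)-4,4a,5,6-tetrahydronaphthalen-2(3H)-one
Conditions: HF·pyridine, THF, 0 → 23 °C
Reagents that add atoms: none
Why: Fluoride cleavage of the silyl ether (desilylation) under mildly acidic conditions frees the C3 alcohol without affecting the trienone or any stereocentre.

**Step 17**
Reactants: 31 (S)-2-methylbutan-1-ol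
Product: 32 (S)-2-methylbutanal
Conditions: TEMPO (cat.), PhI(OAc)2, CH2Cl2, 23 °C; used as a solution
Reagents that add atoms: none
Why: Oxoammonium-mediated (TEMPO) oxidation of the primary alcohol stops at the aldehyde and, being free of base, should leave the α-stereocentre unracemised.

**Step 18**
Reactants: 32 (S)-2-methylbutanal; 33 triethyl (E)-4-phosphonobut-2-enoate
Product: 35 ethyl (2E,4E,6S)-6-methylocta-2,4-dienoate, via lithiated phosphonate 34 (not isolated)
Conditions: LiN(SiMe3)2, THF, −78 °C; then 32, −78 → 0 °C; aq. NH4Cl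
Reagents that add atoms: none
Why: Vinylogous Horner–Wadsworth–Emmons olefination with the γ-lithiated phosphonocrotonate gives the (2E,4E)-dienoate, the stabilised phosphonate favouring the E geometry of the new C4=C5 bond, while addition at −78 °C protects the α-stereocentre of the aldehyde.

**Step 19**
Reactants: 35 ethyl (2E,4E,6S)-6-methylocta-2,4-dienoate
Product: 36 (2E,4E,6S)-6-methylocta-2,4-dienoic acid
Conditions: LiOH, THF/MeOH/H2O, 23 °C; then 1 M HCl
Reagents that add atoms: lithium hydroxide, [Li+].[OH-]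
Why: Saponification of the ethyl ester (base hydrolysis), which leaves the diene geometry and the remote C6 stereocentre untouched.

**Step 20**
Reactants: 30 (4aR,5R,6S)-6-hydroxy-4a,5-dimethyl-3-(propan-2-ylidene)-4,4a,5,6-tetrahydronaphthalen-2(3H)-one; 36 (2E,4E,6S)-6-methylocta-2,4-dienoic acid
Product: 37 (1R,2S,8aR)-1,8a-dimethyl-6-oxo-7-(propan-2-ylidene)-1,2,6,7,8,8a-hexahydronaphthalen-2-yl (2E,4E,6S)-6-methylocta-2,4-dienoate
Conditions: EDC·HCl, DMAP, CH2Cl2, 0 → 23 °C
Reagents that add atoms: none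
Why: Carbodiimide/DMAP acylation (Steglich esterification) of the secondary allylic alcohol by the dienoic acid, with retention at C3 because the C3–O bond is not broken.

**Compound list**

1 | ethanol | CCO | starting material
2 | N,N-diisopropylcarbamoyl chloride | CC(C)N(C(C)C)C(Cl)=O | starting material
3 | ethyl N,N-diisopropylcarbamate | CCOC(=O)N(C(C)C)C(C)C | intermediate
4 | (Z)-2-(but-2-en-2-yl)-4,4,5,5-tetramethyl-1,3,2-dioxaborolane | C/C=C(\C)B1OC(C)(C)C(C)(C)O1 | starting material
5 | (S)-1-lithioethyl N,N-diisopropylcarbamate (sparteine complex) | C[C@H]([Li])OC(=O)N(C(C)C)C(C)C | intermediate (not isolated)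
6 | lithium [(1S)-1-(N,N-diisopropylcarbamoyloxy)ethyl][(2Z)-but-2-en-2-yl](pinacolato)borate | C[C@H]([B-]1(OC(C)(C)C(C)(C)O1)/C(C)=C/C)OC(=O)N(C(C)C)C(C)C.[Li+] | intermediate (not isolated)
7 | 2-[(2R,3E)-3-methylpent-3-en-2-yl]-4,4,5,5-tetramethyl-1,3,2-dioxaborolane | C[C@@H](B1OC(C)(C)C(C)(C)O1)/C(C)=C/C | intermediate
8 | methyl 4-oxobutanoate | COC(=O)CCC=O | starting material
9 | methyl (4S,5R,6Z)-5,6-dimethyl-4-[(4,4,5,5-tetramethyl-1,3,2-dioxaborolan-2-yl)oxy]oct-6-enoate | COC(=O)CC[C@H](OB1OC(C)(C)C(C)(C)O1)[C@H](C)/C(C)=C\C | intermediate (not isolated)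
10 | methyl (4S,5R,6Z)-4-hydroxy-5,6-dimethyloct-6-enoate | COC(=O)CC[C@H](O)[C@H](C)/C(C)=C\C | intermediate (not isolated)
11 | (5S)-5-[(2R,3Z)-3-methylpent-3-en-2-yl]oxolan-2-one | O=C1CC[C@H](O1)[C@H](C)/C(C)=C\C | intermediate
12 | (4S,5R,6Z)-4-hydroxy-N-methoxy-N,5,6-trimethyloct-6-enamide | CON(C)C(=O)CC[C@H](O)[C@H](C)/C(C)=C\C | intermediate
13 | (4S,5R,6Z)-4-(TBS-oxy)-N-methoxy-N,5,6-trimethyloct-6-enamide | CON(C)C(=O)CC[C@H](O[Si](C)(C)C(C)(C)C)[C@H](C)/C(C)=C\C | intermediate
14 | methyl acetate | COC(C)=O | starting material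
15 | lithium enolate of methyl acetate (lithium 1-methoxyethen-1-olate) | C=C(OC)O[Li] | intermediate (not isolated)
16 | methyl (6S,7R,8Z)-6-(TBS-oxy)-7,8-dimethyl-3-oxodec-8-enoate | COC(=O)CC(=O)CC[C@H](O[Si](C)(C)C(C)(C)C)[C@H](C)/C(C)=C\C | intermediate
17 | methyl (2Z,6S,7R,8Z)-6-(TBS-oxy)-7,8-dimethyl-3-{[(trifluoromethyl)sulfonyl]oxy}deca-2,8-dienoate | COC(=O)/C=C(\OS(=O)(=O)C(F)(F)F)CC[C@H](O[Si](C)(C)C(C)(C)C)[C@H](C)/C(C)=C\C | intermediate
18 | methyl (2Z)-2-[(2R,3R,4S)-4-(TBS-oxy)-2-ethenyl-2,3-dimethylcyclohexylidene]acetate | COC(=O)/C=C1/CC[C@H](O[Si](C)(C)C(C)(C)C)[C@H](C)[C@@]1(C)C=C | intermediate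
19 | (2Z)-2-[(2R,3R,4S)-4-(TBS-oxy)-2-ethenyl-2,3-dimethylcyclohexylidene]-N-methoxy-N-methylacetamide | CON(C)C(=O)/C=C1/CC[C@H](O[Si](C)(C)C(C)(C)C)[C@H](C)[C@@]1(C)C=C | intermediate
20 | (1Z)-1-[(2R,3R,4S)-4-(TBS-oxy)-2-ethenyl-2,3-dimethylcyclohexylidene]but-3-en-2-one | C=CC(=O)/C=C1/CC[C@H](O[Si](C)(C)C(C)(C)C)[C@H](C)[C@@]1(C)C=C | intermediate
21 | (4aR,5R,6S)-6-(TBS-oxy)-4a,5-dimethyl-5,6,7,8-tetrahydronaphthalen-2(4aH)-one | CC(C)(C)[Si](C)(C)O[C@H]1CCC2=CC(=O)C=C[C@]2(C)[C@H]1C | intermediate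
22 | (4aR,5R,6S)-6-(TBS-oxy)-4a,5-dimethyl-4,4a,5,6,7,8-hexahydronaphthalen-2(3H)-one | CC(C)(C)[Si](C)(C)O[C@H]1CCC2=CC(=O)CC[C@]2(C)[C@H]1C | intermediate
23 | (4aR,5R,6S)-6-(TBS-oxy)-4a,5-dimethyl-4,4a,5,6-tetrahydronaphthalen-2(3H)-one | CC(C)(C)[Si](C)(C)O[C@H]1C=CC2=CC(=O)CC[C@]2(C)[C@H]1C | intermediate
24 | acetone | CC(C)=O | starting material
25 | lithium (4aR,5R,6S)-6-(TBS-oxy)-4a,5-dimethyl-4,4a,5,6-tetrahydronaphthalen-2-olate | CC(C)(C)[Si](C)(C)O[C@H]1C=CC2=CC(O[Li])=CC[C@]2(C)[C@H]1C | intermediate (not isolated)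
26 | chlorozinc (4aR,5R,6S)-6-(TBS-oxy)-4a,5-dimethyl-4,4a,5,6-tetrahydronaphthalen-2-olate | CC(C)(C)[Si](C)(C)O[C@H]1C=CC2=CC(O[Zn]Cl)=CC[C@]2(C)[C@H]1C | intermediate (not isolated)
27 | (4aR,5R,6S)-6-(TBS-oxy)-3-(2-hydroxypropan-2-yl)-4a,5-dimethyl-4,4a,5,6-tetrahydronaphthalen-2(3H)-one, both C3 epimers | CC(C)(C)[Si](C)(C)O[C@H]1C=CC2=CC(=O)C(C(C)(C)O)C[C@]2(C)[C@H]1C | intermediate
28 | 2-[(4aR,5R,6S)-6-(TBS-oxy)-4a,5-dimethyl-2-oxo-2,3,4,4a,5,6-hexahydronaphthalen-3-yl]propan-2-yl methanesulfonate | CC(C)(C)[Si](C)(C)O[C@H]1C=CC2=CC(=O)C(C(C)(C)OS(C)(=O)=O)C[C@]2(C)[C@H]1C | intermediate (not isolated)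
29 | (4aR,5R,6S)-6-(TBS-oxy)-4a,5-dimethyl-3-(propan-2-ylidene)-4,4a,5,6-tetrahydronaphthalen-2(3H)-one | CC(C)(C)[Si](C)(C)O[C@H]1C=CC2=CC(=O)C(=C(C)C)C[C@]2(C)[C@H]1C | intermediate
30 | (4aR,5R,6S)-6-hydroxy-4a,5-dimethyl-3-(propan-2-ylidene)-4,4a,5,6-tetrahydronaphthalen-2(3H)-one | O[C@H]1C=CC2=CC(=O)C(=C(C)C)C[C@]2(C)[C@H]1C | intermediate
31 | (S)-2-methylbutan-1-ol | CC[C@H](C)CO | starting material
32 | (S)-2-methylbutanal | CC[C@H](C)C=O | intermediate
33 | triethyl (E)-4-phosphonobut-2-enoate | CCOC(=O)/C=C/CP(=O)(OCC)OCC | starting material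
34 | lithium salt of the γ-carbanion of triethyl (E)-4-phosphonobut-2-enoate | CCOC(=O)/C=C/[CH-]P(=O)(OCC)OCC.[Li+] | intermediate (not isolated)
35 | ethyl (2E,4E,6S)-6-methylocta-2,4-dienoate | CC[C@H](C)/C=C/C=C/C(=O)OCC | intermediate
36 | (2E,4E,6S)-6-methylocta-2,4-dienoic acid | CC[C@H](C)/C=C/C=C/C(=O)O | intermediate
37 | (1R,2S,8aR)-1,8a-dimethyl-6-oxo-7-(propan-2-ylidene)-1,2,6,7,8,8a-hexahydronaphthalen-2-yl (2E,4E,6S)-6-methylocta-2,4-dienoate | CC[C@H](C)/C=C/C=C/C(=O)O[C@H]1C=CC2=CC(=O)C(=C(C)C)C[C@]2(C)[C@H]1C | target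

**Step count**

Total: 20 steps. Longest linear sequence: 17 steps (steps 1–16, then step 20); the side-chain acid takes 3 steps (17–19).

**Steps most likely to fail**

1. Step 8 (Heck closure of ring A). Carbopalladation of the hindered trisubstituted alkene may be slower than loss of the triflate by elimination or reduction, or the two faces of C5=C6 may not be distinguished well enough. Fallback: the same C5–C10 bond is made in the polar sense, by intramolecular Hosomi–Sakurai addition of a C5=C6–CH2SiMe3 allylsilane to the C10 ketone. It sets out from 2, 4 and 8. Commercial 2-(trimethylsilyl)ethanol is carbamoylated with 2 to give 2-(trimethylsilyl)ethyl N,N-diisopropylcarbamate F1. Lithiation–borylation with 4 under the conditions of step 2 should give the α-(silylmethyl) allylboronate F2. Allylboration of 8 and lactonisation as in step 3 should give the (Z)-allylsilane lactone F3. Amide opening as in step 4 gives the hydroxy amide F4, and silylation as in step 5 its silyl ether F5. Acylation of lithiated N-methoxy-N-methylacetamide by F5 gives the β-keto amide F6. TiCl4 in CH2Cl2 at −78 °C should then close ring A to the β-hydroxy amide F7, in which C5 carries methyl and vinyl. CH2=CHMgBr gives the hydroxy vinyl ketone F8, ring-closing metathesis as in step 11 gives the hydroxy enone F9, and dehydration (MsCl, Et3N, then DBU) returns to the route at 21.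

2. Step 11 (ring-closing metathesis). Both alkenes are poor partners, an electron-poor vinyl ketone and a vinyl group on a quaternary carbon, so initiation may be slow and the divinyl ketone may oligomerise first. Fallback: from 20, Luche reduction (NaBH4, CeCl3·7H2O, MeOH, −78 °C) gives the bis-allylic alcohol F10, whose carbinol vinyl group should initiate readily. Metathesis with the same catalyst then gives the cyclohexadienol F11, and oxidation with MnO2 returns to the route at 21.

3. Step 13 (dehydrogenation to C1=C2). Hydride abstraction at C2, next to the silyloxy-bearing C3, may be slow, so that over-oxidation or dehydrogenation on the C6–C7 side competes. Fallback: from 22, thermodynamic silylation (TBSOTf, Et3N, CH2Cl2) gives the heteroannular silyl dienol ether F12. Saegusa–Ito oxidation with stoichiometric Pd(OAc)2 (divalent palladium) in MeCN should place palladium at C1 and remove the C2 hydrogen, returning to the route at 23.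

**Further compounds**

F1 | step 8 | 2-(trimethylsilyl)ethyl N,N-diisopropylcarbamate | C[Si](C)(C)CCOC(=O)N(C(C)C)C(C)C
F2 | step 8 | 2-[(2S,3E)-3-methyl-1-(trimethylsilyl)pent-3-en-2-yl]-4,4,5,5-tetramethyl-1,3,2-dioxaborolane | C[Si](C)(C)C[C@@H](B1OC(C)(C)C(C)(C)O1)/C(C)=C/C
F3 | step 8 | (5S)-5-[(2R,3Z)-3-methyl-5-(trimethylsilyl)pent-3-en-2-yl]oxolan-2-one | O=C1CC[C@H](O1)[C@H](C)/C(C)=C\C[Si](C)(C)C
F4 | step 8 | (4S,5R,6Z)-4-hydroxy-N-methoxy-N,5,6-trimethyl-8-(trimethylsilyl)oct-6-enamide | CON(C)C(=O)CC[C@H](O)[C@H](C)/C(C)=C\C[Si](C)(C)C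
F5 | step 8 | (4S,5R,6Z)-4-(TBS-oxy)-N-methoxy-N,5,6-trimethyl-8-(trimethylsilyl)oct-6-enamide | CON(C)C(=O)CC[C@H](O[Si](C)(C)C(C)(C)C)[C@H](C)/C(C)=C\C[Si](C)(C)C
F6 | step 8 | (6S,7R,8Z)-6-(TBS-oxy)-N-methoxy-N,7,8-trimethyl-3-oxo-10-(trimethylsilyl)dec-8-enamide | CON(C)C(=O)CC(=O)CC[C@H](O[Si](C)(C)C(C)(C)C)[C@H](C)/C(C)=C\C[Si](C)(C)C
F7 | step 8 | 2-[(2R,3R,4S)-4-(TBS-oxy)-2-ethenyl-1-hydroxy-2,3-dimethylcyclohexyl]-N-methoxy-N-methylacetamide | CON(C)C(=O)CC1(O)CC[C@H](O[Si](C)(C)C(C)(C)C)[C@H](C)[C@@]1(C)C=C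
F8 | step 8 | 1-[(2R,3R,4S)-4-(TBS-oxy)-2-ethenyl-1-hydroxy-2,3-dimethylcyclohexyl]but-3-en-2-one | C=CC(=O)CC1(O)CC[C@H](O[Si](C)(C)C(C)(C)C)[C@H](C)[C@@]1(C)C=C
F9 | step 8 | (4aR,5R,6S)-6-(TBS-oxy)-8a-hydroxy-4a,5-dimethyl-4a,5,6,7,8,8a-hexahydronaphthalen-2(1H)-one | CC(C)(C)[Si](C)(C)O[C@H]1CCC2(O)CC(=O)C=C[C@]2(C)[C@H]1C
F10 | step 11 | (1Z)-1-[(2R,3R,4S)-4-(TBS-oxy)-2-ethenyl-2,3-dimethylcyclohexylidene]but-3-en-2-ol | C=CC(O)/C=C1/CC[C@H](O[Si](C)(C)C(C)(C)C)[C@H](C)[C@@]1(C)C=C
F11 | step 11 | (4aR,5R,6S)-6-(TBS-oxy)-4a,5-dimethyl-2,4a,5,6,7,8-hexahydronaphthalen-2-ol | CC(C)(C)[Si](C)(C)O[C@H]1CCC2=CC(O)C=C[C@]2(C)[C@H]1C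
F12 | step 13 | (4aR,5R,6S)-2,6-bis(TBS-oxy)-4a,5-dimethyl-3,4,4a,5,6,7-hexahydronaphthalene | CC(C)(C)[Si](C)(C)O[C@H]1CC=C2C=C(O[Si](C)(C)C(C)(C)C)CC[C@]2(C)[C@H]1C
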